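## Analysis of the target

The target 23 is a 2-oxaspiro[4.5]decane. A γ-lactone (C1 carbinol carbon, O2, C3 carbonyl, C4 methylene) and a cyclohex-2-enone (C6 ketone, C7=C8, C9 bearing the acetate, C10 methylene) share the all-carbon quaternary centre C5. C1 carries a (1E,4E)-6-hydroxy-2,6-dimethylhepta-1,4-dienyl chain (C1′ to C6′); these atom labels are used for every intermediate, also for the five-membered precursors in which C7 is still missing. There are three stereocentres, C1 (R), C5 (R) and C9 (S): on the carbocycle the C9 oxygen is cis to C1 and trans to C4, and on the lactone the side chain at C1 is cis to the C6 carbonyl. C9 is 1,3 to C5 across C10, and C1 hangs on C5 by a bond that rotates freely until the lactone is closed, so neither relation follows from a simple vicinal effect. The sensitive groups are the γ-acyloxy enone (base), the allylic C1–O2 bond (it ionises toward a tertiary-stabilised allyl cation under Lewis acids or zerovalent palladium), the skipped diene (migration into conjugation) and the tertiary allylic alcohol (acid). The strategy rests on the C6 ketone lying between quaternary C5 and C7. Deleting C7 leaves a cyclopentanone whose C9 oxygen, C8 and C10 methylenes and carbonyl map onto the commercial enone 6. Because C5 has no hydrogen, C7 can be re-inserted only on the C8 side and the new ketone can be desaturated only to C7=C8.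

## Retrosynthetic reasoning

**23 ⇒ 21 + 22.** The C4′=C5′ bond is cut by cross-metathesis. The tertiary allylic alcohol is the most acid-labile group, so it is brought in last with 22, and the chain travels through the route as an inert allyl terminus.

**21 ⇒ 20 ⇒ 19.** The C9 acetate is traced back to a silyl ether. A C9 acyloxy group β to the C6 ketone of the five-membered stage would be lost by elimination, whereas a silyl ether survives the neutral and Lewis-acidic steps. The forward steps are desilylation and acetylation with retention at C9.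

**19 ⇒ 17.** The C7=C8 alkene is removed. Forward, a dehydrogenation through the enol silane 18 must place the double bond; only C7 carries α-hydrogens, so no regiochemical choice exists.

**17 ⇒ 14 + 15.** C7 is excised by cutting C6–C7 and C7–C8. This is the one disconnection that turns the cyclohexanone into a cyclopentanone with all three stereocentres already in place. Forward, the carbon of 15 must insert between C6 and C8 and not between C6 and C5.

**14 ⇒ 12.** The lactone bond O2–C3 is opened to a γ-hydroxy ester (13, from silyl ether 12). Closure is an acyl substitution that touches no stereocentre.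

**12 ⇒ 9 + 10.** The C4–C5 bond is cut. Forward, the enolate 11, generated regiospecifically by conjugate reduction of enone 9, is alkylated by 10. This creates quaternary C5, and the face of attack fixes C5 relative to C9 and C1.

**9 ⇒ 8 ⇒ 7 + 5, and 7 ⇒ 6.** The C1–C5 bond is cut while C5 is still an sp2 carbon. A Nozaki–Hiyama–Kishi coupling of iodoenone 7 with enal 5 under a chiral chromium complex sets C1 by reagent control, before any other centre is present on that side. Compound 7 comes from 6 by α-iodination.

**5 ⇒ 4 ⇒ 1.** The C2′–methyl bond and the C1–C1′ bond are traced to a syn methylmetallation of the alkyne of 1 followed by one-carbon hydroxymethylation. This fixes the E geometry of the trisubstituted alkene at the outset.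

## Alternatives that were turned down

**Alternative 1:** Disconnection of C5–C6 and C9–C10 by a Diels–Alder reaction of 2-methoxyfuran A1 with α-methylene-γ-butyrolactone A2, giving the oxygen-bridged ketal A3.
- For: one step from two achiral commercial compounds builds the whole carbocycle with C6 (as ketal), C7=C8 and the C9 oxygen at the right oxidation level. On ring construction this is shorter than ring enlargement plus dehydrogenation, and on this point it is stronger.
- Against: in A3 the lactone carbonyl sits on the carbon that corresponds to C1, while C3 is at the alcohol level. The lactone must therefore be turned round by redox steps, and the side chain must be added at C1 next to the finished quaternary centre with only acyclic-type control. The absolute configuration would also depend on an enantioselective, exo-selective cycloaddition of a reversible furan diene with a 1,1-disubstituted dienophile.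
- Comparison: the chosen route is longer in the carbocycle but takes C9 from the chiral pool and sets C1 before C5 becomes quaternary.

**Alternative 2:** Disconnection of C5–C10 by a semipinacol rearrangement of the epoxy alcohol A4. A Lewis acid opens the C5–C1 epoxide at C5 while a ring methylene of the symmetric cyclopentenol migrates anti, giving the β-hydroxy ketone A5.
- For: C1 and C5 both derive stereospecifically from one epoxide, and the symmetric migrating ring removes any question of which carbon shifts. On the C1/C5 relation this is stronger than the chosen route, which needs a ligand-controlled coupling and a face-selective alkylation.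
- Against: A5 has no oxygen at C9 and carries its alkene at C8=C9. The C9 stereocentre would have to be made late, by oxidation of a remote alkene under 1,3-control from C5 only. The enantioselective epoxidation beside a tertiary carbinol is demanding, ionisation at the propargylic C1 competes, and the side chain must still be built from the propynyl group.
- Comparison: the chosen route is weakest where this one is strong, but it secures C9, the centre this alternative controls least.

**Alternative 3:** Disconnection of C5–C1 by a palladium-catalysed dearomatising allylation. Zerovalent palladium ionises one arylacetate of the acylal A6, and the tethered phenol attacks through its ipso carbon to give the spiro dienone A7.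
- For: the lactone, C1, C5 and the complete side chain arrive in one catalytic asymmetric step along a biosynthesis-like path. It is by far the shortest plan and clearly stronger on step economy.
- Against: the key step combines several uncertain selectivities: C-attack at a substituted ipso carbon against O-allylation, discrimination of enantiotopic leaving groups on a π-allyl with a trisubstituted terminus (syn/anti exchange threatens the E geometry), and exposure of the free tertiary allylic alcohol. A7 then still needs hydrolysis of the C9 enol ether and a reduction at C9 controlled only across the ring.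
- Comparison: the chosen route spends more steps, but its risk sits in a ring enlargement of a known type, and C9 is never in question.

Key step: step 8

Assumption: in step 4 the valinol-derived oxazoline–sulfonamide ligand is used as the enantiomer that delivers the (1R)-carbinol; which enantiomer that is has to be fixed by a trial with each, and both are accessible.

## Route

Step 1
Reactants: 1 pent-1-en-4-yne
Product: 4 (2E)-3-methylhexa-2,5-dien-1-ol, via alkenylalane 2 (not isolated), via lithium alkenylaluminate 3 (not isolated)
Conditions: Me3Al, Cp2ZrCl2 (20 mol%), CH2Cl2, 0 °C → rt; volatiles removed; n-BuLi, THF–hexane, −78 °C; (CH2O)n, −78 °C → rt; aq. HCl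
Reagents that add atoms: trimethylaluminium C[Al](C)C; formaldehyde (as paraformaldehyde) C=O
Why: Zirconium-catalysed methylalumination (Negishi carboalumination) adds CH3 and Al syn across the terminal alkyne with Al on the terminal carbon, which fixes the E geometry; the isolated vinyl group is not carbometallated under these conditions, and the aluminate is hydroxymethylated with retention.

Step 2
Reactants: 4 (2E)-3-methylhexa-2,5-dien-1-ol
Product: 5 (2E)-3-methylhexa-2,5-dienal
Conditions: MnO2, CH2Cl2, rt
Reagents that add atoms: none
Why: MnO2 oxidises allylic alcohols under neutral conditions, so the skipped diene should not move into conjugation and the E geometry is kept.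

Step 3
Reactants: 6 (4R)-4-[(tert-butyldimethylsilyl)oxy]cyclopent-2-en-1-one
Product: 7 (4R)-4-[(tert-butyldimethylsilyl)oxy]-2-iodocyclopent-2-en-1-one
Conditions: I2, pyridine, CH2Cl2, 0 °C → rt
Reagents that add atoms: iodine II
Why: α-Iodination of an enone by conjugate addition of pyridine, iodination of the enolate and elimination (Baylis–Hillman-type); the C9 centre is not enolisable in this sequence and keeps its configuration.

Step 4
Reactants: 7 (4R)-4-[(tert-butyldimethylsilyl)oxy]-2-iodocyclopent-2-en-1-one; 5 (2E)-3-methylhexa-2,5-dienal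
Product: 8 (4R)-4-[(tert-butyldimethylsilyl)oxy]-2-[(1R,2E)-1-hydroxy-3-methylhexa-2,5-dien-1-yl]cyclopent-2-en-1-one
Conditions: CrCl2 (3 equiv), N-[2-(4-isopropyl-4,5-dihydrooxazol-2-yl)-6-methylphenyl]methanesulfonamide (single enantiomer, 3.3 equiv), Et3N, THF, rt; then NiCl2 (10 mol%), 7, 5, rt; aqueous work-up
Reagents that add atoms: none
Why: Asymmetric Nozaki–Hiyama–Kishi coupling: nickel inserts into the C–I bond, the alkenyl group passes to trivalent chromium and adds 1,2 to the aldehyde only, which forms C1–C5. The chromium-bound chiral sulfonamide selects the aldehyde face and so sets C1 (R); the remote C9 centre has little say.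

Step 5
Reactants: 8 (4R)-4-[(tert-butyldimethylsilyl)oxy]-2-[(1R,2E)-1-hydroxy-3-methylhexa-2,5-dien-1-yl]cyclopent-2-en-1-one
Product: 9 (4R)-4-[(tert-butyldimethylsilyl)oxy]-2-[(1R,2E)-3-methyl-1-[(triethylsilyl)oxy]hexa-2,5-dien-1-yl]cyclopent-2-en-1-one
Conditions: Et3SiCl, imidazole, DMF, 0 °C
Reagents that add atoms: chlorotriethylsilane CC[Si](Cl)(CC)CC
Why: Standard silylation of a secondary alcohol; it keeps the hydroxyl away from the hydride of step 6 and gives a group that can later be removed in the presence of the C9 silyl ether.

Step 6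
Reactants: 9 (4R)-4-[(tert-butyldimethylsilyl)oxy]-2-[(1R,2E)-3-methyl-1-[(triethylsilyl)oxy]hexa-2,5-dien-1-yl]cyclopent-2-en-1-one; 10 methyl bromoacetate
Product: 12 methyl 2-[(1R,4S)-4-[(tert-butyldimethylsilyl)oxy]-1-[(1R,2E)-3-methyl-1-[(triethylsilyl)oxy]hexa-2,5-dien-1-yl]-2-oxocyclopentyl]acetate, via lithium enolate 11 (not isolated)
Conditions: LiBH(s-Bu)3 (L-Selectride), THF, −78 °C; then 10 (excess), HMPA, −78 → −40 °C
Reagents that add atoms: none
Why: Conjugate reduction by the hindered borohydride gives the regiodefined enolate 11 (C5=C6), which cannot expel the C9 silyloxy group, and its SN2 alkylation forms C4–C5 and the quaternary centre (reductive alkylation of an enone). The electrophile should enter anti to the C9 silyloxy group on the envelope flap; in the rotamer that relieves 1,3-allylic strain (C1–H toward the enolate oxygen) the C1 silyloxy group lies on that same shielded face, so both elements direct C4 trans to the C9 oxygen.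

Step 7
Reactants: 12 methyl 2-[(1R,4S)-4-[(tert-butyldimethylsilyl)oxy]-1-[(1R,2E)-3-methyl-1-[(triethylsilyl)oxy]hexa-2,5-dien-1-yl]-2-oxocyclopentyl]acetate
Product: 14 (1R,5R,8S)-8-[(tert-butyldimethylsilyl)oxy]-1-[(1E)-2-methylpenta-1,4-dien-1-yl]-2-oxaspiro[4.4]nonane-3,6-dione, via hydroxy ester 13 (not isolated)
Conditions: PPTS, MeOH, 0 °C → rt; then PPTS (cat.), toluene, 50 °C
Reagents that add atoms: none
Why: Mild acidic methanolysis removes the secondary triethylsilyl ether and leaves the tert-butyldimethylsilyl ether; the freed γ-hydroxy ester lactonises by acyl substitution, helped by the quaternary C5 (Thorpe–Ingold effect). No base is present, so the β-silyloxy ketone should not eliminate.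

Step 8
Reactants: 14 (1R,5R,8S)-8-[(tert-butyldimethylsilyl)oxy]-1-[(1E)-2-methylpenta-1,4-dien-1-yl]-2-oxaspiro[4.4]nonane-3,6-dione; 15 (trimethylsilyl)diazomethane
Product: 17 (1R,5R,9R)-9-[(tert-butyldimethylsilyl)oxy]-1-[(1E)-2-methylpenta-1,4-dien-1-yl]-2-oxaspiro[4.5]decane-3,6-dione, via C7-silyl ketone 16 (not isolated)
Conditions: Sc(OTf)3 (10 mol%), CH2Cl2, −20 → 0 °C; then 0.5 M HCl, THF, 0 °C
Reagents that add atoms: none
Why: Sc(OTf)3 activates the C6 carbonyl, the nucleophilic carbon of 15 adds to it, and the diazonium betaine loses N2 in concert with a 1,2-shift of a ring carbon from C6 to the new carbon C7; this forms C6–C7 and C7–C8 and gives the C7-silyl ketone 16 (in part as its enol silane), from which dilute acid removes silicon. The closest known reaction type is the Lewis acid-catalysed homologation of cycloalkanones with silyl diazomethane, in which 2,2-disubstituted ketones such as 17-oxo steroids enlarge by migration of the methylene carbon. The six-membered carbocycle is not closed from a chain; it arises by ring enlargement, that is by insertion of C7 into the C6–C8 bond of the five-membered ring. No lasting stereocentre is made: C7 is stereogenic only in 16 and ends as a methylene, and C1, C5 and C9 take no part. The selectivity needed is migration of C8 and not of C5; the bulky Me3Si group secures it, because in the betaine it turns away from the fully substituted C5 and so places the C6–C8 bond antiperiplanar to the leaving N2. A second homologation is held back because 16 is hindered and largely enolised as a silyl ether. The C9 silyloxy group is β to the ketone, but the medium contains no base and the Lewis acid is catalytic and cold, so loss of silanol is not expected; after the step the oxygen is γ to the carbonyl and this hazard is gone.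

Step 9
Reactants: 17 (1R,5R,9R)-9-[(tert-butyldimethylsilyl)oxy]-1-[(1E)-2-methylpenta-1,4-dien-1-yl]-2-oxaspiro[4.5]decane-3,6-dione
Product: 19 (1R,5R,9S)-9-[(tert-butyldimethylsilyl)oxy]-1-[(1E)-2-methylpenta-1,4-dien-1-yl]-2-oxaspiro[4.5]dec-7-ene-3,6-dione, via enol silane 18 (not isolated)
Conditions: Me3SiOTf, Et3N, CH2Cl2, 0 °C; then Pd(OAc)2 (1.1 equiv), MeCN, rt
Reagents that add atoms: none
Why: Soft enolisation of the ketone can go only toward C7 because C5 is quaternary, and the lactone methylene is far less acidic. In the Saegusa–Ito oxidation the palladium enolate loses a β-hydrogen from C8, which gives the C7=C8 enone.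

Step 10
Reactants: 19 (1R,5R,9S)-9-[(tert-butyldimethylsilyl)oxy]-1-[(1E)-2-methylpenta-1,4-dien-1-yl]-2-oxaspiro[4.5]dec-7-ene-3,6-dione
Product: 20 (1R,5R,9S)-9-hydroxy-1-[(1E)-2-methylpenta-1,4-dien-1-yl]-2-oxaspiro[4.5]dec-7-ene-3,6-dione
Conditions: HF·pyridine, pyridine, THF, 0 °C → rt
Reagents that add atoms: none
Why: Buffered fluoride desilylation cleaves the Si–O bond without touching C9; the absence of base protects the γ-hydroxy enone and the lactone.

Step 11
Reactants: 20 (1R,5R,9S)-9-hydroxy-1-[(1E)-2-methylpenta-1,4-dien-1-yl]-2-oxaspiro[4.5]dec-7-ene-3,6-dione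
Product: 21 (1R,5R,9S)-1-[(1E)-2-methylpenta-1,4-dien-1-yl]-3,6-dioxo-2-oxaspiro[4.5]dec-7-en-9-yl acetate
Conditions: Ac2O, pyridine, DMAP (cat.), CH2Cl2, 0 °C
Reagents that add atoms: acetic anhydride CC(=O)OC(C)=O
Why: DMAP-catalysed O-acylation of the secondary allylic alcohol proceeds with retention at C9 under conditions too mild to eliminate the new acetate.

Step 12
Reactants: 21 (1R,5R,9S)-1-[(1E)-2-methylpenta-1,4-dien-1-yl]-3,6-dioxo-2-oxaspiro[4.5]dec-7-en-9-yl acetate; 22 2-methylbut-3-en-2-ol
Product: 23 (1R,5R,9S)-1-[(1E,4E)-6-hydroxy-2,6-dimethylhepta-1,4-dien-1-yl]-3,6-dioxo-2-oxaspiro[4.5]dec-7-en-9-yl acetate, (+)-miliusane XVII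
Conditions: 22 (10 equiv), second-generation Grubbs catalyst RuCl2(=CHPh)(H2IMes)(PCy3) (5–10 mol%), 1,4-benzoquinone (10 mol%), CH2Cl2, 40 °C
Reagents that add atoms: none
Why: Olefin cross-metathesis between the terminal vinyl group and a hindered tertiary allylic alcohol that homodimerises slowly should give the cross product as the E isomer. The trisubstituted alkene and the enone are inert to the catalyst, and benzoquinone suppresses migration of the skipped double bond.

## Compound list

1 | pent-1-en-4-yne | C=CCC#C | starting material
2 | dimethyl[(1E)-2-methylpenta-1,4-dien-1-yl]alane | C[Al](C)/C=C(\C)CC=C | intermediate (not isolated)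
3 | lithium butyldimethyl[(1E)-2-methylpenta-1,4-dien-1-yl]aluminate | [Li+].CCCC[Al-](C)(C)/C=C(\C)CC=C | intermediate (not isolated)
4 | (2E)-3-methylhexa-2,5-dien-1-ol | OC/C=C(\C)CC=C | intermediate
5 | (2E)-3-methylhexa-2,5-dienal | O=C/C=C(\C)CC=C | intermediate
6 | (4R)-4-[(tert-butyldimethylsilyl)oxy]cyclopent-2-en-1-one | CC(C)(C)[Si](C)(C)O[C@@H]1CC(=O)C=C1 | starting material
7 | (4R)-4-[(tert-butyldimethylsilyl)oxy]-2-iodocyclopent-2-en-1-one | CC(C)(C)[Si](C)(C)O[C@@H]1CC(=O)C(I)=C1 | intermediate
8 | (4R)-4-[(tert-butyldimethylsilyl)oxy]-2-[(1R,2E)-1-hydroxy-3-methylhexa-2,5-dien-1-yl]cyclopent-2-en-1-one | CC(C)(C)[Si](C)(C)O[C@@H]1CC(=O)C([C@H](O)/C=C(\C)CC=C)=C1 | intermediate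
9 | (4R)-4-[(tert-butyldimethylsilyl)oxy]-2-[(1R,2E)-3-methyl-1-[(triethylsilyl)oxy]hexa-2,5-dien-1-yl]cyclopent-2-en-1-one | CC(C)(C)[Si](C)(C)O[C@@H]1CC(=O)C([C@H](O[Si](CC)(CC)CC)/C=C(\C)CC=C)=C1 | intermediate
10 | methyl bromoacetate | COC(=O)CBr | starting material
11 | lithium (4S)-4-[(tert-butyldimethylsilyl)oxy]-2-[(1R,2E)-3-methyl-1-[(triethylsilyl)oxy]hexa-2,5-dien-1-yl]cyclopent-1-en-1-olate | CC(C)(C)[Si](C)(C)O[C@@H]1CC(O[Li])=C([C@H](O[Si](CC)(CC)CC)/C=C(\C)CC=C)C1 | intermediate (not isolated)
12 | methyl 2-[(1R,4S)-4-[(tert-butyldimethylsilyl)oxy]-1-[(1R,2E)-3-methyl-1-[(triethylsilyl)oxy]hexa-2,5-dien-1-yl]-2-oxocyclopentyl]acetate | CC(C)(C)[Si](C)(C)O[C@@H]1CC(=O)[C@](CC(=O)OC)([C@H](O[Si](CC)(CC)CC)/C=C(\C)CC=C)C1 | intermediate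
13 | methyl 2-[(1R,4S)-4-[(tert-butyldimethylsilyl)oxy]-1-[(1R,2E)-1-hydroxy-3-methylhexa-2,5-dien-1-yl]-2-oxocyclopentyl]acetate | CC(C)(C)[Si](C)(C)O[C@@H]1CC(=O)[C@](CC(=O)OC)([C@H](O)/C=C(\C)CC=C)C1 | intermediate (not isolated)
14 | (1R,5R,8S)-8-[(tert-butyldimethylsilyl)oxy]-1-[(1E)-2-methylpenta-1,4-dien-1-yl]-2-oxaspiro[4.4]nonane-3,6-dione (C8 of this name is C9 of the target numbering) | CC(C)(C)[Si](C)(C)O[C@@H]1CC(=O)[C@@]2(CC(=O)O[C@@H]2/C=C(\C)CC=C)C1 | intermediate
15 | (trimethylsilyl)diazomethane | C[Si](C)(C)C=[N+]=[N-] | starting material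
16 | (1R,5R,9S)-9-[(tert-butyldimethylsilyl)oxy]-1-[(1E)-2-methylpenta-1,4-dien-1-yl]-7-(trimethylsilyl)-2-oxaspiro[4.5]decane-3,6-dione, both C7 epimers | CC(C)(C)[Si](C)(C)O[C@@H]1CC([Si](C)(C)C)C(=O)[C@@]2(CC(=O)O[C@@H]2/C=C(\C)CC=C)C1 | intermediate (not isolated)
17 | (1R,5R,9R)-9-[(tert-butyldimethylsilyl)oxy]-1-[(1E)-2-methylpenta-1,4-dien-1-yl]-2-oxaspiro[4.5]decane-3,6-dione | CC(C)(C)[Si](C)(C)O[C@@H]1CCC(=O)[C@@]2(CC(=O)O[C@@H]2/C=C(\C)CC=C)C1 | intermediate
18 | (1R,5R,9R)-9-[(tert-butyldimethylsilyl)oxy]-1-[(1E)-2-methylpenta-1,4-dien-1-yl]-6-[(trimethylsilyl)oxy]-2-oxaspiro[4.5]dec-6-en-3-one | CC(C)(C)[Si](C)(C)O[C@@H]1CC=C(O[Si](C)(C)C)[C@@]2(CC(=O)O[C@@H]2/C=C(\C)CC=C)C1 | intermediate (not isolated)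
19 | (1R,5R,9S)-9-[(tert-butyldimethylsilyl)oxy]-1-[(1E)-2-methylpenta-1,4-dien-1-yl]-2-oxaspiro[4.5]dec-7-ene-3,6-dione | CC(C)(C)[Si](C)(C)O[C@@H]1C=CC(=O)[C@@]2(CC(=O)O[C@@H]2/C=C(\C)CC=C)C1 | intermediate
20 | (1R,5R,9S)-9-hydroxy-1-[(1E)-2-methylpenta-1,4-dien-1-yl]-2-oxaspiro[4.5]dec-7-ene-3,6-dione | O[C@@H]1C=CC(=O)[C@@]2(CC(=O)O[C@@H]2/C=C(\C)CC=C)C1 | intermediate
21 | (1R,5R,9S)-1-[(1E)-2-methylpenta-1,4-dien-1-yl]-3,6-dioxo-2-oxaspiro[4.5]dec-7-en-9-yl acetate | CC(=O)O[C@@H]1C=CC(=O)[C@@]2(CC(=O)O[C@@H]2/C=C(\C)CC=C)C1 | intermediate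
22 | 2-methylbut-3-en-2-ol | CC(C)(O)C=C | starting material
23 | (1R,5R,9S)-1-[(1E,4E)-6-hydroxy-2,6-dimethylhepta-1,4-dien-1-yl]-3,6-dioxo-2-oxaspiro[4.5]dec-7-en-9-yl acetate, (+)-miliusane XVII | CC(=O)O[C@@H]1C=CC(=O)[C@@]2(CC(=O)O[C@@H]2/C=C(\C)C/C=C/C(C)(C)O)C1 | target

## Step count and least certain steps

Total: 12 steps. Longest linear sequence: 11 steps (from 1 through steps 1, 2 and 4–12); the branch from 6 comprises 10 steps.

**Step 8 (key step).** Addition of the diazo carbon to the carbonyl beside the quaternary centre may be slow. Lewis acid-driven side processes could then gain ground: loss of the C9 silyloxy group by β-elimination, ionisation of the allylic C1–O2 bond with epimerisation at C1, or partial migration of C5 in place of C8.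
Fallback, from 14 to 19, an Ito–Saegusa ring enlargement in which the position of the new carbon is fixed by construction:
- Soft enolisation of 14 (Me3SiOTf, Et3N, CH2Cl2, 0 °C), possible only toward C8, gives the trimethylsilyl enol ether F1.
- Cyclopropanation with Et2Zn and CH2I2 (CH2Cl2, 0 °C), where the electron-rich enol ether should react ahead of the isolated alkenes, gives the silyloxybicyclo[3.1.0]hexane F2.
- FeCl3 in DMF at 0 °C cleaves the internal cyclopropane bond oxidatively to the ring-enlarged β-chloro ketone F3.
- NaOAc in MeOH removes HCl and gives enone 19, where the route is rejoined; step 9 is then not needed.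

**Step 6.** Direct 1,2-reduction of the carbonyl may compete with conjugate reduction. C-alkylation of the tetrasubstituted enolate may be slow enough for proton exchange with the product, whose C8 enolate would expel the C9 silyloxy group. The C1 silyloxy group may also be lost from 11, and face selectivity at C5 would erode if the assumed C1 rotamer is not dominant.
Fallback, from 9 to 12: copper hydride-catalysed 1,4-hydrosilylation of 9 ([(Ph3P)CuH]6 cat., PhMe2SiH, toluene, rt) gives the isolable dimethylphenylsilyl enol ether F4, free of boron and with the enolate position locked. MeLi (THF, 0 °C) then releases the lithium enolate 11 cleanly, and alkylation with 10 and HMPA at −78 °C returns to 12.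

**Step 4.** The chiral chromium complex may control C1 poorly with this cyclic α-keto alkenyl nucleophile, giving a mixture of C1 epimers, and reductive loss of iodine from 7 can accompany a slow coupling.
Fallback, from 7 and 5 to 8: ligand-free coupling (CrCl2, NiCl2 cat., DMF, rt) gives 8 together with its (1S)-epimer F5, which is separated by chromatography. Mitsunobu inversion of F5 (4-nitrobenzoic acid, PPh3, diisopropyl azodicarboxylate, toluene, 0 °C) gives the (1R)-4-nitrobenzoate F6, and mild methanolysis (K2CO3 cat., MeOH, 0 °C) returns 8.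

**Step 9.** Palladium may engage the other π-systems: migration of the terminal double bond of the skipped diene, or ionisation of the allylic lactone by the zerovalent palladium that is released.
Fallback, from 18 to 19 without palladium: the enol silane 18 is treated with PhSeCl (CH2Cl2, −78 °C) to give the C7-phenylselanyl ketone F7. Oxidation with H2O2 and pyridine (CH2Cl2, 0 °C) then triggers syn-elimination of the selenoxide to enone 19.

## Further compounds

F1 | step 8 | trimethylsilyl enol ether of 14 (C6–OSiMe3, C6=C8) | CC(C)(C)[Si](C)(C)O[C@@H]1C=C(O[Si](C)(C)C)[C@@]2(CC(=O)O[C@@H]2/C=C(\C)CC=C)C1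
F2 | step 8 | silyloxybicyclo[3.1.0]hexane from F1 (new CH2 bridging C6 and C8) | CC(C)(C)[Si](C)(C)O[C@@H]1C3CC3(O[Si](C)(C)C)[C@@]2(CC(=O)O[C@@H]2/C=C(\C)CC=C)C1
F3 | step 8 | ring-enlarged β-chloro ketone (chlorine on C8) | CC(C)(C)[Si](C)(C)O[C@@H]1C(Cl)CC(=O)[C@@]2(CC(=O)O[C@@H]2/C=C(\C)CC=C)C1
F4 | step 6 | dimethylphenylsilyl enol ether of the conjugate-reduced ketone | CC(C)(C)[Si](C)(C)O[C@@H]1CC(O[Si](C)(C)c2ccccc2)=C([C@H](O[Si](CC)(CC)CC)/C=C(\C)CC=C)C1
F5 | step 4 | (1S)-epimer of 8 | CC(C)(C)[Si](C)(C)O[C@@H]1CC(=O)C([C@@H](O)/C=C(\C)CC=C)=C1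
F6 | step 4 | (1R)-4-nitrobenzoate of 8 | CC(C)(C)[Si](C)(C)O[C@@H]1CC(=O)C([C@H](OC(=O)c2ccc(cc2)[N+](=O)[O-])/C=C(\C)CC=C)=C1
F7 | step 9 | C7-phenylselanyl derivative of 17 | CC(C)(C)[Si](C)(C)O[C@@H]1CC([Se]c2ccccc2)C(=O)[C@@]3(CC(=O)O[C@@H]3/C=C(\C)CC=C)C1
A1 | alternative 1 | 2-methoxyfuran | COc1ccco1
A2 | alternative 1 | α-methylene-γ-butyrolactone | C=C1CCOC1=O
A3 | alternative 1 | exo spiro cycloadduct, 1-methoxy-7-oxabicyclo[2.2.1]hept-5-ene spiro-fused to the butyrolactone | CO[C@@]12C=C[C@@H](O1)C[C@@]23C(=O)OCC3
A4 | alternative 2 | methyl 2-[2-(1-hydroxycyclopent-3-en-1-yl)-3-(prop-1-yn-1-yl)oxiran-2-yl]acetate, enantiomer as drawn | COC(=O)C[C@]1(O[C@@H]1C#CC)C2(O)CC=CC2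
A5 | alternative 2 | methyl 2-[1-(1-hydroxybut-2-yn-1-yl)-2-oxocyclohex-4-en-1-yl]acetate, target configuration at C1 and C5 | COC(=O)C[C@@]1([C@H](O)C#CC)CC=CCC1=O
A6 | alternative 3 | (2E,5E)-7-hydroxy-3,7-dimethylocta-2,5-diene-1,1-diyl bis[2-(2-hydroxy-5-methoxyphenyl)acetate] | COc1ccc(O)c(CC(=O)OC(OC(=O)Cc2cc(OC)ccc2O)/C=C(\C)C/C=C/C(C)(C)O)c1
A7 | alternative 3 | spiro lactone cyclohexa-2,4-dienone with C9 methyl enol ether | COC1C=CC(=O)[C@@]2(CC(=O)O[C@@H]2/C=C(\C)C/C=C/C(C)(C)O)C=1
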